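**Retrosynthetic overview**
- The target, a 2,3-cis-(2S,3R)-2,3-diaryl-2,3-dihydrobenzofuran, comes from neutral hydrogenolysis of its tris-benzyl ether in the last step.
- The dihydrofuran ring is the only ring built (all benzene rings are bought); it is closed late by an invertive Mitsunobu O1–C2 etherification of a (1R,2R)-1,2,2-triarylethanol.
- Both stereocentres come from one asymmetric transfer hydrogenation with dynamic kinetic resolution of a racemic, epimerisable α,α-diaryl ketone.
- Key C3–C3a bond: an α-oxo carbenium (enolonium equivalent) from an α-diazo deoxybenzoin is captured by unprotected dihydroresveratrol; the ketone α-carbon and the arene carbon are both natural nucleophiles.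
- The diazoketone comes from diazo transfer onto a deoxybenzoin made from a benzylzinc reagent and an aroyl chloride.

Assumption: the SMILES is read as the 2,3-cis (2S,3R) isomer, and 4-(benzyloxy)benzoyl chloride, 3,5-bis(benzyloxy)benzyl bromide and dihydroresveratrol are taken as catalogue compounds.

**Step 1**
Reactants: 1 4-(benzyloxy)benzoyl chloride; 2 3,5-bis(benzyloxy)benzyl bromide
Product: 4 1-[4-(benzyloxy)phenyl]-2-[3,5-bis(benzyloxy)phenyl]ethan-1-one, via benzylzinc bromide 3 (not isolated)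
Conditions: Zn dust, THF, 0 °C; then 1, Pd(PPh3)4 (2 mol%), THF, 0 °C to rt
Reagents that add atoms: none
Why: Zinc inserts into the benzylic C–Br bond and the benzylzinc is acylated by the aroyl chloride under zerovalent palladium catalysis (Negishi acylation), which stops at the ketone; no stereocentre is formed.

**Step 2**
Reactants: 4 1-[4-(benzyloxy)phenyl]-2-[3,5-bis(benzyloxy)phenyl]ethan-1-one
Product: 5 1-[4-(benzyloxy)phenyl]-2-[3,5-bis(benzyloxy)phenyl]-2-diazoethan-1-one
Conditions: p-ABSA, DBU, MeCN, 0 °C to rt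
Reagents that add atoms: 4-acetamidobenzenesulfonyl azide (p-ABSA), CC(=O)Nc1ccc(cc1)S(=O)(=O)N=[N+]=[N-]
Why: The CH2 flanked by aryl and aroyl is acidic enough for DBU and its enolate takes N2 from the sulfonyl azide (Regitz diazo transfer), avoiding the ring halogenation that an α-bromination of these electron-rich arenes would risk; no stereocentre.

**Step 3**
Reactants: 5 1-[4-(benzyloxy)phenyl]-2-[3,5-bis(benzyloxy)phenyl]-2-diazoethan-1-one; 6 dihydroresveratrol, 5-[2-(4-hydroxyphenyl)ethyl]benzene-1,3-diol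
Product: 7 racemic 1-[4-(benzyloxy)phenyl]-2-[3,5-bis(benzyloxy)phenyl]-2-{2,4-dihydroxy-6-[2-(4-hydroxyphenyl)ethyl]phenyl}ethan-1-one
Conditions: B(C6F5)3 (10 mol%), 6 (3 equiv), CH2Cl2/MeNO2 2:1, −20 °C to 0 °C, 5 added over 2 h; Et3N quench
Reagents that add atoms: none
Why: Proposed new method: B(C6F5)3 binds the carbonyl oxygen of 5 and N2 leaves, so the former enolate α-carbon becomes an α-oxo carbenium (enolonium equivalent) that is captured in a Friedel–Crafts sense by C4 of the resorcinol ring of 6, its kinetically most nucleophilic carbon (ortho to one OH, para to the other, two equivalent sites; the hydrogen-bonded ortho OH steers the electrophile and C–H is preferred over O–H insertion), giving 7 with a racemic, labile α-stereocentre; the closest known reaction types are the B(C6F5)3-catalysed ortho C–H alkylation of free phenols with α-aryl-α-diazoesters and the C-alkylation of electron-rich phenols by α-haloketones.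

**Step 4**
Reactants: 7 racemic 1-[4-(benzyloxy)phenyl]-2-[3,5-bis(benzyloxy)phenyl]-2-{2,4-dihydroxy-6-[2-(4-hydroxyphenyl)ethyl]phenyl}ethan-1-one
Product: 8 (1R,2R)-1-[4-(benzyloxy)phenyl]-2-[3,5-bis(benzyloxy)phenyl]-2-{2,4-dihydroxy-6-[2-(4-hydroxyphenyl)ethyl]phenyl}ethan-1-ol
Conditions: RuCl(p-cymene)[(R,R)-TsDPEN] (2 mol%), HCO2H/Et3N 1:1, DMF, 40 °C
Reagents that add atoms: none
Why: The doubly benzylic α-proton of 7 epimerises quickly in the formate/amine medium while the (R,R)-catalyst delivers hydride to one carbonyl face (same sense as acetophenone, giving the 1R carbinol) and reduces fastest the ketone enantiomer whose bulky 2,6-disubstituted aryl sits anti to the incoming hydride (Felkin–Anh), so both centres are set as (1R,2R) in one Noyori–Ikariya asymmetric transfer hydrogenation with dynamic kinetic resolution, here extended from α-aryl and α-heteroatom ketones to an acyclic α,α-diaryl ketone.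

**Step 5**
Reactants: 8 (1R,2R)-1-[4-(benzyloxy)phenyl]-2-[3,5-bis(benzyloxy)phenyl]-2-{2,4-dihydroxy-6-[2-(4-hydroxyphenyl)ethyl]phenyl}ethan-1-ol
Product: 9 (2S,3R)-2-[4-(benzyloxy)phenyl]-3-[3,5-bis(benzyloxy)phenyl]-4-[2-(4-hydroxyphenyl)ethyl]-2,3-dihydro-1-benzofuran-6-ol (2,3-cis)
Conditions: PPh3, DIAD, THF, −20 °C to 0 °C
Reagents that add atoms: none
Why: Mitsunobu etherification: the oxyphosphonium of the secondary alcohol is displaced intramolecularly (5-exo-tet) by the ortho phenol with inversion at the carbinol carbon (1R becomes 2S) while the neighbouring centre is untouched (stays R), which converts the Felkin alcohol into the 2,3-cis ring; the two remote phenols cannot reach the carbinol carbon intramolecularly.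

**Step 6**
Reactants: 9 (2S,3R)-2-[4-(benzyloxy)phenyl]-3-[3,5-bis(benzyloxy)phenyl]-4-[2-(4-hydroxyphenyl)ethyl]-2,3-dihydro-1-benzofuran-6-ol
Product: 10 (2S,3R)-3-(3,5-dihydroxyphenyl)-2-(4-hydroxyphenyl)-4-[2-(4-hydroxyphenyl)ethyl]-2,3-dihydro-1-benzofuran-6-ol (target, 2,3-cis)
Conditions: H2 (1 atm), 10% Pd/C, EtOAc/EtOH, rt, stopped at full debenzylation
Reagents that add atoms: none
Why: Hydrogenolysis of the three aryl benzyl ethers over Pd/C under neutral conditions avoids the acid or base that would open the 2-(4-hydroxyphenyl) ring to a quinone methide and epimerise C2 to the trans isomer; both stereocentres are carried through unchanged.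

**Compound list**
1 | 4-(benzyloxy)benzoyl chloride | O=C(Cl)c1ccc(OCc2ccccc2)cc1 | starting material
2 | 3,5-bis(benzyloxy)benzyl bromide | BrCc1cc(OCc2ccccc2)cc(OCc2ccccc2)c1 | starting material
3 | [3,5-bis(benzyloxy)benzyl]zinc bromide (not isolated) | Br[Zn]Cc1cc(OCc2ccccc2)cc(OCc2ccccc2)c1 | intermediate
4 | 1-[4-(benzyloxy)phenyl]-2-[3,5-bis(benzyloxy)phenyl]ethan-1-one | O=C(Cc1cc(OCc2ccccc2)cc(OCc2ccccc2)c1)c1ccc(OCc2ccccc2)cc1 | intermediate
5 | 1-[4-(benzyloxy)phenyl]-2-[3,5-bis(benzyloxy)phenyl]-2-diazoethan-1-one | O=C(C(=[N+]=[N-])c1cc(OCc2ccccc2)cc(OCc2ccccc2)c1)c1ccc(OCc2ccccc2)cc1 | intermediate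
6 | dihydroresveratrol, 5-[2-(4-hydroxyphenyl)ethyl]benzene-1,3-diol | Oc1ccc(CCc2cc(O)cc(O)c2)cc1 | starting material
7 | racemic 1-[4-(benzyloxy)phenyl]-2-[3,5-bis(benzyloxy)phenyl]-2-{2,4-dihydroxy-6-[2-(4-hydroxyphenyl)ethyl]phenyl}ethan-1-one | O=C(c1ccc(OCc2ccccc2)cc1)C(c1cc(OCc2ccccc2)cc(OCc2ccccc2)c1)c1c(O)cc(O)cc1CCc1ccc(O)cc1 | intermediate
8 | (1R,2R)-1-[4-(benzyloxy)phenyl]-2-[3,5-bis(benzyloxy)phenyl]-2-{2,4-dihydroxy-6-[2-(4-hydroxyphenyl)ethyl]phenyl}ethan-1-ol | O[C@@H](c1ccc(OCc2ccccc2)cc1)[C@H](c1cc(OCc2ccccc2)cc(OCc2ccccc2)c1)c1c(O)cc(O)cc1CCc1ccc(O)cc1 | intermediate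
9 | (2S,3R)-2-[4-(benzyloxy)phenyl]-3-[3,5-bis(benzyloxy)phenyl]-4-[2-(4-hydroxyphenyl)ethyl]-2,3-dihydro-1-benzofuran-6-ol | Oc1ccc(CCc2cc(O)cc3c2[C@@H](c2cc(OCc4ccccc4)cc(OCc4ccccc4)c2)[C@@H](c2ccc(OCc4ccccc4)cc2)O3)cc1 | intermediate
10 | (2S,3R)-3-(3,5-dihydroxyphenyl)-2-(4-hydroxyphenyl)-4-[2-(4-hydroxyphenyl)ethyl]-2,3-dihydro-1-benzofuran-6-ol | Oc1ccc(CCc2cc(O)cc3c2[C@@H](c2cc(O)cc(O)c2)[C@@H](c2ccc(O)cc2)O3)cc1 | target

**Step count and risks**
Total step count: 6. Longest linear sequence: 6 (steps 1 to 6; compound 6 enters at step 3).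

Most likely to fail:

Step 3. The risks are alkylation at C2 between the two hydroxyls instead of C4, O–H insertion, a Wolff-type aryl shift of the diazoketone, and acid-driven cyclodehydration of 7 to the benzofuran. Fallback: reverse the polarity on the arene instead of on the ketone. Setting out from 6, silylation (TBSCl, imidazole, DMF) gives the tris(tert-butyldimethylsilyl) ether F1. Bromination with NBS (MeCN, 0 °C) goes para to a silyloxy group and ortho to the side chain, as for 3,5-dialkoxytoluenes, and gives the aryl bromide F2. Palladium-catalysed α-arylation of deoxybenzoin 4 with F2 (Pd2(dba)3, XPhos, K3PO4, toluene, 100 °C) gives the silyl-protected triaryl ketone F3. Buffered fluoride (TBAF, AcOH, THF, 0 °C) then comes back to the route at 7.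

Step 4. The risks are low diastereo- or enantioselectivity, a slow reduction of this hindered ketone, or the anti alcohol being favoured. Fallback: separate diastereocontrol from enantiocontrol. Setting out from 7, NaBH4 (MeOH/THF, −40 °C) under Felkin–Anh substrate control gives the racemic syn alcohol, that is 8 together with its (1S,2S)-enantiomer F4. Preparative chiral SFC comes back to the route at 8, and F4 is recycled by Dess–Martin oxidation to 7.

Step 5. The risks are ionisation of the 4-benzyloxybenzylic oxyphosphonium (giving the trans ring) and elimination to a triarylethene. Fallback: close the furan ring before the stereocentres exist. Setting out from 7, acid (p-TsOH, toluene, 60 °C) gives the 2,3-diarylbenzofuran F5. Enantioselective cis-hydrogenation of its C2=C3 bond (Ru(cod)(2-methylallyl)2 with the chiral N-heterocyclic carbene from (R,R)-SINpEt·HBF4 and KOtBu, H2 60 bar, toluene) adds both hydrogens to one face and comes back to the route at 9. The ligand enantiomer is chosen for 2S,3R, and 9 is polished by chiral SFC if needed.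

**Further compounds**
F1 | step 3 | 1,3-bis(tert-butyldimethylsilyloxy)-5-{2-[4-(tert-butyldimethylsilyloxy)phenyl]ethyl}benzene | CC(C)(C)[Si](C)(C)Oc1ccc(CCc2cc(O[Si](C)(C)C(C)(C)C)cc(O[Si](C)(C)C(C)(C)C)c2)cc1
F2 | step 3 | 2-bromo-1,5-bis(tert-butyldimethylsilyloxy)-3-{2-[4-(tert-butyldimethylsilyloxy)phenyl]ethyl}benzene | CC(C)(C)[Si](C)(C)Oc1ccc(CCc2cc(O[Si](C)(C)C(C)(C)C)cc(O[Si](C)(C)C(C)(C)C)c2Br)cc1
F3 | step 3 | racemic 1-[4-(benzyloxy)phenyl]-2-[3,5-bis(benzyloxy)phenyl]-2-{2,4-bis(tert-butyldimethylsilyloxy)-6-[2-(4-(tert-butyldimethylsilyloxy)phenyl)ethyl]phenyl}ethan-1-one | O=C(c1ccc(OCc2ccccc2)cc1)C(c1cc(OCc2ccccc2)cc(OCc2ccccc2)c1)c1c(O[Si](C)(C)C(C)(C)C)cc(O[Si](C)(C)C(C)(C)C)cc1CCc1ccc(O[Si](C)(C)C(C)(C)C)cc1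
F4 | step 4 | (1S,2S)-1-[4-(benzyloxy)phenyl]-2-[3,5-bis(benzyloxy)phenyl]-2-{2,4-dihydroxy-6-[2-(4-hydroxyphenyl)ethyl]phenyl}ethan-1-ol | O[C@H](c1ccc(OCc2ccccc2)cc1)[C@@H](c1cc(OCc2ccccc2)cc(OCc2ccccc2)c1)c1c(O)cc(O)cc1CCc1ccc(O)cc1
F5 | step 5 | 2-[4-(benzyloxy)phenyl]-3-[3,5-bis(benzyloxy)phenyl]-4-[2-(4-hydroxyphenyl)ethyl]-1-benzofuran-6-ol | Oc1ccc(CCc2cc(O)cc3oc(-c4ccc(OCc5ccccc5)cc4)c(-c4cc(OCc5ccccc5)cc(OCc5ccccc5)c4)c23)cc1
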